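The strategy rests on disconnecting the C7–H bond of the carbinol, with C9 carried as a methyl ester. In the racemic β-keto ester precursor, C8 carries the ether oxygen to ring B (the methyl vanillate ring) and sits between the C7 ketone on ring A (the 3,4-dimethoxyphenyl ring) and the C9 ester carbonyl, so C8–H is acidic and C8 epimerises freely. A single asymmetric transfer hydrogenation under dynamic kinetic resolution should therefore convert the racemate into one threo isomer, setting C7 and C8 together. The precursor comes in two steps from methyl vanillate; afterwards the C9 ester is taken to the methyl group by reduction, iodination and deiodination.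

Key step: step 3

Remark: locants follow the 8-O-4' neolignan convention (C7 = carbinol carbon on ring A, C8 = carbon bearing the ether oxygen to ring B, C9 = terminal carbon); the target is the threo (7S,8S) isomer, and the C8 descriptor reads R while C9 is an ester or CH2I and S while C9 is CH2OH or CH3 only because CIP priorities change, the configuration being the same throughout.

Step 1
Reactants: 1 methyl vanillate (methyl 4-hydroxy-3-methoxybenzoate); 2 methyl bromoacetate
Product: 3 methyl 3-methoxy-4-(2-methoxy-2-oxoethoxy)benzoate
Conditions: K2CO3, acetone, reflux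
Reagents that add atoms: none
Why: Williamson ether synthesis: the potassium phenoxide of 1 displaces bromide from the unhindered α-bromo ester 2 by SN2, and the weak carbonate base in an aprotic solvent leaves both methyl esters intact.

Step 2
Reactants: 3 methyl 3-methoxy-4-(2-methoxy-2-oxoethoxy)benzoate; 4 3,4-dimethoxybenzoyl chloride
Product: 6 racemic methyl 3-(3,4-dimethoxyphenyl)-2-[2-methoxy-4-(methoxycarbonyl)phenoxy]-3-oxopropanoate, via lithium ester enolate 5 (not isolated)
Conditions: LiN(SiMe3)2 (2.1 equiv), THF, −78 °C; then 4, −78 → −40 °C; AcOH quench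
Reagents that add atoms: none
Why: Crossed Claisen-type C-acylation of a preformed lithium ester enolate with an acid chloride: the second equivalent of base deprotonates the more acidic β-keto ester as it forms so that it cannot quench unreacted enolate 5, the hindered amide base at −78 °C spares the benzoate ester, and no stereocontrol is needed because C8 is meant to be racemic and labile.

Step 3
Reactants: 6 racemic methyl 3-(3,4-dimethoxyphenyl)-2-[2-methoxy-4-(methoxycarbonyl)phenoxy]-3-oxopropanoate
Product: 7 methyl (2R,3S)-3-(3,4-dimethoxyphenyl)-3-hydroxy-2-[2-methoxy-4-(methoxycarbonyl)phenoxy]propanoate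
Conditions: RuCl[(R,R)-TsDPEN](p-cymene) (2 mol %), HCO2H/Et3N (5:2), CH2Cl2, 30 °C
Reagents that add atoms: none
Why: Transfer hydrogenation: formate turns the precatalyst into the 18-electron ruthenium hydride, which delivers hydride to C7 and the ligand N–H proton to the carbonyl oxygen through a six-membered outer-sphere transition state, while unreacted 6 keeps racemising at C8 through its enol in the formic acid/triethylamine buffer. The closest known reaction is the Noyori–Ikariya asymmetric transfer hydrogenation of α-alkoxy β-keto esters under dynamic kinetic resolution, which gives syn α-alkoxy β-hydroxy esters; the aryloxy substrate belongs to the same class. No ring is closed and no skeletal bond is formed; only the C7–H bond is made. C7 is set by the catalyst: the CH/π contact between the cymene ligand and ring A fixes the carbonyl face, and the (R,R) ligand places the hydroxyl as in (R)-1-phenylethanol, which reads 3S here because C8 outranks ring A. C8 is set by kinetic selection in the same transition state: the epimer that can hold its C8–O bond anti to the incoming hydride with the small C8–H beside the hydride path (polar Felkin–Anh arrangement, no chelation) is reduced faster, which gives the syn (threo) 2R,3S product. The step needs epimerisation to outrun reduction and the ketone to react in the presence of two esters: the first is secured by the C8–H acidity created by the flanking ketone, ester and aryloxy oxygen together with slow hydride transfer to the electron-rich ketone, the second by the inertness of esters toward the ruthenium hydride.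

Step 4
Reactants: 7 methyl (2R,3S)-3-(3,4-dimethoxyphenyl)-3-hydroxy-2-[2-methoxy-4-(methoxycarbonyl)phenoxy]propanoate
Product: 8 methyl 4-{[(1S,2S)-1-(3,4-dimethoxyphenyl)-1,3-dihydroxypropan-2-yl]oxy}-3-methoxybenzoate
Conditions: NaBH4, THF/MeOH, 0 °C → rt
Reagents that add atoms: none
Why: Chemoselective borohydride reduction of an ester: the aliphatic methyl ester, activated by its α-aryloxy and β-hydroxy groups, is reduced by NaBH4 in the presence of methanol well before the conjugated, electron-rich benzoate ester, and the low temperature keeps retro-aldol cleavage and C8 epimerisation from competing, so both stereocentres are carried through.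

Step 5
Reactants: 8 methyl 4-{[(1S,2S)-1-(3,4-dimethoxyphenyl)-1,3-dihydroxypropan-2-yl]oxy}-3-methoxybenzoate
Product: 9 methyl 4-{[(1S,2R)-1-(3,4-dimethoxyphenyl)-1-hydroxy-3-iodopropan-2-yl]oxy}-3-methoxybenzoate
Conditions: PPh3, I2, imidazole, THF, 0 °C → rt
Reagents that add atoms: iodine, II
Why: Appel-type iodination under Garegg–Samuelsson conditions: the unhindered primary C9 hydroxyl forms the alkoxyphosphonium ion and is displaced by iodide (SN2) much faster than the hindered secondary C7 hydroxyl, and the imidazole buffer prevents acid-promoted ionisation at the benzylic C7, so neither stereocentre is touched.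

Step 6
Reactants: 9 methyl 4-{[(1S,2R)-1-(3,4-dimethoxyphenyl)-1-hydroxy-3-iodopropan-2-yl]oxy}-3-methoxybenzoate
Product: 10 methyl 4-{[(1S,2S)-1-(3,4-dimethoxyphenyl)-1-hydroxypropan-2-yl]oxy}-3-methoxybenzoate (CNP0078567.1)
Conditions: Bu3SnH, AIBN (cat.), PhMe, 80 °C
Reagents that add atoms: none
Why: Radical chain dehalogenation: the tributyltin radical abstracts iodine from C9 and the resulting primary radical takes hydrogen from Bu3SnH faster than it can fragment, under neutral conditions that leave the free C7 hydroxyl, the benzoate ester and both stereocentres unchanged.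

Compound list
1 | methyl vanillate (methyl 4-hydroxy-3-methoxybenzoate) | COC(=O)c1ccc(O)c(OC)c1 | starting material
2 | methyl bromoacetate | COC(=O)CBr | starting material
3 | methyl 3-methoxy-4-(2-methoxy-2-oxoethoxy)benzoate | COC(=O)COc1ccc(C(=O)OC)cc1OC | intermediate
4 | 3,4-dimethoxybenzoyl chloride | COc1ccc(C(Cl)=O)cc1OC | starting material
5 | lithium 1-methoxy-2-[2-methoxy-4-(methoxycarbonyl)phenoxy]ethen-1-olate (lithium ester enolate of 3) | [Li+].[O-]C(OC)=COc1ccc(C(=O)OC)cc1OC | intermediate (not isolated)
6 | racemic methyl 3-(3,4-dimethoxyphenyl)-2-[2-methoxy-4-(methoxycarbonyl)phenoxy]-3-oxopropanoate | COC(=O)c1ccc(OC(C(=O)OC)C(=O)c2ccc(OC)c(OC)c2)c(OC)c1 | intermediate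
7 | methyl (2R,3S)-3-(3,4-dimethoxyphenyl)-3-hydroxy-2-[2-methoxy-4-(methoxycarbonyl)phenoxy]propanoate | COC(=O)c1ccc(O[C@@H](C(=O)OC)[C@@H](O)c2ccc(OC)c(OC)c2)c(OC)c1 | intermediate
8 | methyl 4-{[(1S,2S)-1-(3,4-dimethoxyphenyl)-1,3-dihydroxypropan-2-yl]oxy}-3-methoxybenzoate | COC(=O)c1ccc(O[C@@H](CO)[C@@H](O)c2ccc(OC)c(OC)c2)c(OC)c1 | intermediate
9 | methyl 4-{[(1S,2R)-1-(3,4-dimethoxyphenyl)-1-hydroxy-3-iodopropan-2-yl]oxy}-3-methoxybenzoate | COC(=O)c1ccc(O[C@@H](CI)[C@@H](O)c2ccc(OC)c(OC)c2)c(OC)c1 | intermediate
10 | methyl 4-{[(1S,2S)-1-(3,4-dimethoxyphenyl)-1-hydroxypropan-2-yl]oxy}-3-methoxybenzoate (CNP0078567.1) | COC(=O)c1ccc(O[C@@H](C)[C@@H](O)c2ccc(OC)c(OC)c2)c(OC)c1 | target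

Total step count: 6
Longest linear sequence: 6 steps, from methyl vanillate 1.

Steps most likely to fail

Step 3. Hydride transfer may not discriminate well enough between the two rapidly interconverting C8 epimers of 6, or may be too slow at the electron-rich ketone, so that the syn selectivity or the conversion falls short. The fallback replaces catalyst control by an auxiliary-controlled syn glycolate aldol (Evans aldol) and sets out from 3. Saponification of the more electrophilic aliphatic ester (LiOH, one equivalent, THF/H2O, 0 °C) should give 2-[2-methoxy-4-(methoxycarbonyl)phenoxy]acetic acid F1. Activation with pivaloyl chloride/Et3N and coupling with (R)-4-benzyloxazolidin-2-one in the presence of LiCl should give (R)-4-benzyl-3-{[2-methoxy-4-(methoxycarbonyl)phenoxy]acetyl}oxazolidin-2-one F2. Its Z boron enolate (Bu2BOTf, iPr2NEt, CH2Cl2, −78 °C) should add to 3,4-dimethoxybenzaldehyde through a Zimmerman–Traxler transition state to give the syn adduct (R)-4-benzyl-3-[(2R,3S)-3-(3,4-dimethoxyphenyl)-3-hydroxy-2-{2-methoxy-4-(methoxycarbonyl)phenoxy}propanoyl]oxazolidin-2-one F3. Reductive removal of the auxiliary with NaBH4 in THF/H2O brings the route back at diol 8.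

Step 2. O-acylation or double acylation of the enolate, consumption of the acid chloride by the amide base, or proton exchange may stall C-acylation. The fallback sets out from 3 and replaces the acyl chloride by the aldehyde. Aldol addition of the enolate (LiN(iPr)2, THF, −78 °C) to 3,4-dimethoxybenzaldehyde should give racemic methyl 3-(3,4-dimethoxyphenyl)-3-hydroxy-2-[2-methoxy-4-(methoxycarbonyl)phenoxy]propanoate F4 as a mixture of diastereomers. The mixture is acceptable, because oxidation of the benzylic alcohol (Dess–Martin periodinane, CH2Cl2) removes one centre and leaves the other labile; the route is rejoined at 6.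

Step 5. The electron-rich benzylic C7 hydroxyl may be activated as well, for example through a phosphorane bridging both hydroxyls, leading to ionisation at C7 with loss of configuration, substitution or ether closure. The fallback sets out from 8 and avoids phosphonium activation. Sulfonylation of the primary hydroxyl (TsCl, pyridine, 0 °C) should give methyl 4-{[(1S,2S)-1-(3,4-dimethoxyphenyl)-1-hydroxy-3-(tosyloxy)propan-2-yl]oxy}-3-methoxybenzoate F5. Finkelstein exchange (NaI, butanone, reflux) then rejoins the route at iodide 9.

Further compounds
F1 | step 3 | 2-[2-methoxy-4-(methoxycarbonyl)phenoxy]acetic acid | COC(=O)c1ccc(OCC(=O)O)c(OC)c1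
F2 | step 3 | (R)-4-benzyl-3-{[2-methoxy-4-(methoxycarbonyl)phenoxy]acetyl}oxazolidin-2-one | COC(=O)c1ccc(OCC(=O)N2[C@H](Cc3ccccc3)COC2=O)c(OC)c1
F3 | step 3 | (R)-4-benzyl-3-[(2R,3S)-3-(3,4-dimethoxyphenyl)-3-hydroxy-2-{2-methoxy-4-(methoxycarbonyl)phenoxy}propanoyl]oxazolidin-2-one | COC(=O)c1ccc(O[C@@H](C(=O)N2[C@H](Cc3ccccc3)COC2=O)[C@@H](O)c4ccc(OC)c(OC)c4)c(OC)c1
F4 | step 2 | racemic methyl 3-(3,4-dimethoxyphenyl)-3-hydroxy-2-[2-methoxy-4-(methoxycarbonyl)phenoxy]propanoate (mixture of diastereomers) | COC(=O)c1ccc(OC(C(=O)OC)C(O)c2ccc(OC)c(OC)c2)c(OC)c1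
F5 | step 5 | methyl 4-{[(1S,2S)-1-(3,4-dimethoxyphenyl)-1-hydroxy-3-(tosyloxy)propan-2-yl]oxy}-3-methoxybenzoate | COC(=O)c1ccc(O[C@@H](COS(=O)(=O)c2ccc(C)cc2)[C@@H](O)c3ccc(OC)c(OC)c3)c(OC)c1
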